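## The problem

The target 16 is a flavonol: a 4H-chromen-4-one (rings A and C) carrying the 4-hydroxy-3-methoxyphenyl ring B on C2, hydroxyls on C3, C5 and C7, and a 1-(4-hydroxy-3,5-dimethoxyphenyl)ethyl group on C8. Its only stereocentre is the methine of that side chain, Cα (R), which is doubly benzylic and too remote from ring C to direct anything there; it must be set by a catalyst, and the C2 stereocentre of any flavanone precursor has to be handled independently. A second problem is positional: a ring A with three oxygens and one carbon substituent can close ring C through either ortho oxygen, giving the 8- or the 6-substituted chromanone, and a free 5-hydroxyflavanone can interconvert the two by opening to its chalcone in acid or base. The fragile points are the five free phenols, the C8–Cα bond to the phloroglucinol-type ring (liable to acid-induced cleavage), and above all the Cα–H bond. This bond lies para to the syringyl hydroxyl and is the first one that quinone-type or radical oxidants attack, giving a quinone methide, so the oxidation level of ring C (C3–OH and C2=C3) cannot be adjusted late with ordinary oxidants on the free phenol. The way in is that the matching (2S)-flavanone 14 has a C3 methylene between the C4 carbonyl and the C2 methine, set in a 5,7-dihydroxychroman-4-one with a 4'-hydroxylated ring B. That is the recognition pattern of flavonol synthases, which oxidise exactly this C3–H inside an active site.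

## Retrosynthesis

**16 to 14.** The last disconnection removes the C3–O bond and the C2–C3 unsaturation of ring C and leads to the (2S)-flavanone 14 by way of the dihydroflavonol 15. The neighbouring cuts would carry the C3 oxygen through the synthesis in protected form, or install it on a protected flavone and deprotect afterwards. Both lengthen the endgame, and any late chemical oxidation of the free pentaphenol meets the Cα–H bond first. With the oxidation placed last and inside an enzyme, no freely diffusing oxidant reaches Cα–H and nothing remains to be deprotected. Compound 14 lacks one oxygen and one double bond but has a second stereocentre, C2, which must be S. The forward reaction must hydroxylate C3, desaturate C2–C3, and tolerate a large C8 substituent.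

**14 to 13.** Four O–benzyl bonds are cut. Benzyl is chosen because its removal is neutral. Acid or base on 14 would open ring C to a chalcone with both ortho hydroxyls free, and reclosure would scramble C2 and give the 6-substituted isomer. Compound 13 is no simpler in skeleton than 14, but it is stable to chromatography and regiochemically locked. The forward step must remove four benzyl groups without touching the C4 ketone or the benzylic C2–O1 bond.

**13 to 12.** No skeletal bond is cut here; only the C2 configuration is released, which leads back to the flavanone 12 as the pair of its C2 epimers. A catalyst-controlled construction of C2 would add a second uncertain catalytic step on a crowded, electron-rich ring system, whereas the two components of 12 are diastereomers and can be parted by chromatography. The sorting is placed at the protected stage because there the unwanted (2R) half of 12 can be epimerised through the single chalcone 11 and returned, without any leak into the 6-substituted series. The forward operation needs a workable separation and a clean base-mediated re-equilibration.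

**12 to 11.** The O1–C2 bond is cut, giving the 2'-hydroxychalcone 11. The point of this cut is that 11 has only one free phenol, the one ortho to the arylethyl group, so ring closure can only give the 8-substituted flavanone. The alternative of closing ring C on a fully deprotected chalcone would leave the 6/8 choice open. The precursor has one stereocentre fewer. The forward oxa-Michael addition cannot be steered by the remote Cα, so it is asked only for the constitution, and both C2 configurations are accepted in 12.

**11 to 9 and 10.** The enone C=C bond is cut in the aldol sense, giving the acetophenone 9 and the commercial aldehyde 10 (O-benzylvanillin). This brings in ring B in one convergent step. The forward condensation needs only aqueous base, which does not threaten Cα, since Cα is meta to the carbon carrying the acetyl group and gains no extra acidity.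

**9 to 8.** The Cα–H bond and one methyl C–H bond are cut, giving the 1,1-diarylethene 8. A Friedel–Crafts alkylation of ring A with a 1-arylethyl cation or quinone methide would form the same centre, but racemic and with a 3- versus 5-position ambiguity. Hydrogenation of 8 makes the stereocentre the business of one catalyst. The two aryl groups of 8 differ sharply: ring A is ortho,ortho'-dioxygenated and twisted out of the alkene plane, whereas the syringyl ring can be coplanar. That difference is what a chiral iridium catalyst can read.

**8 to 6 and 3.** The bond between ring A and the alkene carbon is cut, giving the aryl iodide 6 and the N-tosylhydrazone 3, which couple under palladium catalysis through the diazoalkane 7. The neighbouring cut, addition of an aryl-metal reagent to the acetyl group of 5, would consume the acetyl group needed for ring C. It would then force a Lewis-acid acetylation of a benzyl-protected, acid-sensitive diarylethane with an ortho/para question. The chosen cut keeps the acetyl group of 5 and fixes the site of the side chain through the iodide.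

**6 to 5 to 4, and 3 to 2 to 1.** The carbon–iodine bond of 6 is cut to give 5. The forward iodination must go ortho to the chelated phenol and not between the two benzyloxy groups. The two benzyl ethers of 5 go back to commercial 2,4,6-trihydroxyacetophenone 4, whose chelated hydroxyl is the one left free. Hydrazone 3 comes from the ketone 2, the benzyl ether of commercial acetosyringone 1.

## Roads not taken

**Alternative 1:** Ring C is cut at O1–C8a. The precursor would be the bromo diketone A2, in which an aryl bromide sits at the future C8a and the C3 oxygen is already present as a benzyloxy group on the central carbon of a 1,3-diketone. CuI with 1,10-phenanthroline and K2CO3 would couple the enolate oxygen with the aryl bromide and close the pyranone, giving the pentabenzyl flavonol A1. Hydrogenolysis would then give 16.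
- Merits: the 8-substitution is fixed by the position of the bromine. No oxidation is ever carried out in the presence of Cα–H, no C2 stereocentre arises, and every step is a known reaction type.
- Weak points: the bromine in A2 lies between the acyl carbon and the carbon bearing the bulky arylethyl group, so the carbon–oxygen coupling is doubly ortho-hindered. The pentasubstituted ring A needs a regiocontrolled bromination. The 2-benzyloxy-1,3-diketone needs a hindered enolate acylation. The sequence would be several steps longer.
- Comparison: on certainty this road is the stronger one, since it raises neither the enzyme-acceptance question nor the late chemoselectivity question, and it needs no sorting of C2 epimers. The chosen plan sets against it a less crowded ring A, an endgame with no deprotection after the oxidation, and a chemical fallback that also ends at a benzylated flavonol.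

**Alternative 2:** The weight is put on the stereocentre. The 1,1-diarylethene A4 would be made by adding the aryllithium from bromide A5 to the acetyl group of 5 and dehydrating. It would be hydrogenated under [Ir(cod)(L*)]BArF4 (L* a chiral phosphinooxazoline) to the phenol A3.
- Merits: the substrate is simpler than 8, has no chelating hydroxy ketone, and offers a free phenol next to the alkene as a possible directing group. Compound A3 would be reached in one or two steps fewer than 9 is here.
- Weak points: the acetyl group of 5 is used up, so A3 must be acetylated ortho to the phenol. That means acid on a benzyl-protected, electron-rich diarylethane, with a choice between the ortho and para positions and a risk of benzyl loss or C8–Cα cleavage. The aryllithium addition to a hindered, phenoxide-deactivated ketone is also uncertain. The plan says nothing about the oxidation level of ring C, which is the harder problem.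
- Comparison: A4 is the better hydrogenation substrate. The chosen route uses the same hydrogenation (step 6) but on an alkene that already carries the acetyl group. Once the acetylation of A3 is counted, the two roads to ketone 9 are of nearly equal length, and the chosen one offers regiochemical certainty and no acid after the stereocentre exists.

**Alternative 3:** The C2–C1' bond is cut. The 8-substituted chromone A7 and the boronic acid A8 would be joined by Pd(TFA)2 with 2,2'-bipyridine under O2, in which divalent palladium adds the aryl group to C2, eliminates, and is reoxidised from zerovalent palladium. The product is the flavone A6.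
- Merits: ring B enters late and is easily varied. There is no flavanone, so no C2 epimers and no 6/8 scrambling.
- Weak points: A6 lacks the C3 hydroxyl, so an epoxidation or metalation–oxidation and then a deprotection must follow. The chromone A7 needs extra steps from 9. The coupling would run under oxidising conditions with Cα–H present, although protected.
- Comparison: this road is all known chemistry and avoids both the enzyme and the separation of C2 epimers, which is in its favour. It offers no shorter way to the flavone, since A6 is also reachable in one step from chalcone 11, as the fallback for step 11 shows. The chosen plan sets against it the direct delivery of the C3 hydroxyl on the unprotected molecule.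

Key step: step 11

Assumption: 4-(benzyloxy)-3-methoxybenzaldehyde 10 is bought (it is O-benzylvanillin), and in step 6 the ligand antipode is chosen to deliver the (1R) product, since the sense of induction is not predicted here.

## Route

Step 1
Reactants: 1 1-(4-hydroxy-3,5-dimethoxyphenyl)ethanone (acetosyringone)
Product: 2 1-[4-(benzyloxy)-3,5-dimethoxyphenyl]ethanone
Conditions: BnBr, K2CO3, DMF, 60 °C
Reagents that add atoms: benzyl bromide, BrCc1ccccc1
Why: Williamson ether synthesis on a phenol; the flanking methoxy groups slow but do not prevent O-alkylation, and the ketone is inert to carbonate.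

Step 2
Reactants: 2 1-[4-(benzyloxy)-3,5-dimethoxyphenyl]ethanone
Product: 3 N'-{(1E)-1-[4-(benzyloxy)-3,5-dimethoxyphenyl]ethylidene}-4-methylbenzenesulfonohydrazide
Conditions: TsNHNH2, MeOH, 60 °C
Reagents that add atoms: 4-methylbenzenesulfonohydrazide, Cc1ccc(cc1)S(=O)(=O)NN
Why: Condensation of an aryl methyl ketone with tosylhydrazide to the N-tosylhydrazone, which normally crystallises from the alcohol as the E isomer.

Step 3
Reactants: 4 1-(2,4,6-trihydroxyphenyl)ethanone
Product: 5 1-[2,4-bis(benzyloxy)-6-hydroxyphenyl]ethanone
Conditions: BnBr (2.1 equiv), K2CO3, DMF, rt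
Reagents that add atoms: benzyl bromide, BrCc1ccccc1
Why: Selective Williamson etherification; one ortho hydroxyl stays hydrogen-bonded to the acetyl carbonyl and is the least nucleophilic, so the para and the other ortho oxygen are benzylated.

Step 4
Reactants: 5 1-[2,4-bis(benzyloxy)-6-hydroxyphenyl]ethanone
Product: 6 1-[4,6-bis(benzyloxy)-2-hydroxy-3-iodophenyl]ethanone
Conditions: I2 (0.4 equiv), HIO3 (0.2 equiv), EtOH/H2O, rt
Reagents that add atoms: iodine, II; iodic acid, OI(=O)=O
Why: Electrophilic aromatic iodination; in 2-hydroxy-4,6-dialkoxyacetophenones the position ortho to the chelated phenol is the usual site of attack, and here the other free position is additionally shielded by two benzyloxy groups. The site is to be confirmed by HMBC from the chelated hydroxyl proton.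

Step 5
Reactants: 6 1-[4,6-bis(benzyloxy)-2-hydroxy-3-iodophenyl]ethanone; 3 N'-{(1E)-1-[4-(benzyloxy)-3,5-dimethoxyphenyl]ethylidene}-4-methylbenzenesulfonohydrazide
Product: 8 1-{4,6-bis(benzyloxy)-3-[1-(4-(benzyloxy)-3,5-dimethoxyphenyl)ethenyl]-2-hydroxyphenyl}ethanone, via aryldiazoethane 7 (not isolated)
Conditions: Pd2(dba)3 (cat.), XPhos (cat.), LiOtBu (3.5 equiv), 1,4-dioxane, 100 °C
Reagents that add atoms: none
Why: Barluenga coupling: base converts 3 into the diazoalkane 7, which forms a palladium carbene with the arylpalladium iodide from 6; aryl migration and β-hydride elimination from the methyl group give the 1,1-diarylethene. The reaction type is established for ortho-substituted 1,1-diarylethenes, and the phenol is carried through as its lithium phenoxide, hence the excess of base.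

Step 6
Reactants: 8 1-{4,6-bis(benzyloxy)-3-[1-(4-(benzyloxy)-3,5-dimethoxyphenyl)ethenyl]-2-hydroxyphenyl}ethanone
Product: 9 1-{4,6-bis(benzyloxy)-3-[(1R)-1-(4-(benzyloxy)-3,5-dimethoxyphenyl)ethyl]-2-hydroxyphenyl}ethanone
Conditions: [Ir(cod)((S)-tBu-PHOX)]BArF4 or its antipode (cat.), H2 (50 bar), CH2Cl2, rt
Reagents that add atoms: none
Why: Iridium-catalysed asymmetric hydrogenation of a 1,1-diarylethene; the catalyst should distinguish the twisted, ortho,ortho'-dioxygenated ring A from the coplanar syringyl ring and so set Cα, with the ligand antipode chosen for R. The homogeneous catalyst does not cleave benzyl ethers or reduce the aryl ketone.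

Step 7
Reactants: 9 1-{4,6-bis(benzyloxy)-3-[(1R)-1-(4-(benzyloxy)-3,5-dimethoxyphenyl)ethyl]-2-hydroxyphenyl}ethanone; 10 4-(benzyloxy)-3-methoxybenzaldehyde
Product: 11 (2E)-1-{4,6-bis(benzyloxy)-3-[(1R)-1-(4-(benzyloxy)-3,5-dimethoxyphenyl)ethyl]-2-hydroxyphenyl}-3-[4-(benzyloxy)-3-methoxyphenyl]prop-2-en-1-one
Conditions: KOH, EtOH/THF/H2O, rt
Reagents that add atoms: none
Why: Claisen–Schmidt condensation of a 2-hydroxyacetophenone with a non-enolisable aldehyde; elimination gives the E enone. Cα is meta to the acyl-bearing carbon and is not acidified, so its configuration should hold; any flavanone formed early is carried into step 8.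

Step 8
Reactants: 11 (2E)-1-{4,6-bis(benzyloxy)-3-[(1R)-1-(4-(benzyloxy)-3,5-dimethoxyphenyl)ethyl]-2-hydroxyphenyl}-3-[4-(benzyloxy)-3-methoxyphenyl]prop-2-en-1-one
Product: 12 (2RS)-5,7-bis(benzyloxy)-2-[4-(benzyloxy)-3-methoxyphenyl]-8-[(1R)-1-(4-(benzyloxy)-3,5-dimethoxyphenyl)ethyl]-2,3-dihydro-4H-chromen-4-one (the pair of C2 epimers, Cα uniformly R)
Conditions: NaOAc, EtOH, reflux
Reagents that add atoms: none
Why: Intramolecular oxa-Michael addition (6-endo-trig) of the only free phenol, which fixes the side chain at C8; a 6'-alkoxy group favours the flavanone side of the equilibrium. The remote Cα cannot steer the new C2 centre, so both C2 configurations are expected in comparable amounts and are taken on together as 12.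

Step 9
Reactants: 12 (2RS)-5,7-bis(benzyloxy)-2-[4-(benzyloxy)-3-methoxyphenyl]-8-[(1R)-1-(4-(benzyloxy)-3,5-dimethoxyphenyl)ethyl]-2,3-dihydro-4H-chromen-4-one (the pair of C2 epimers)
Product: 13 (2S)-5,7-bis(benzyloxy)-2-[4-(benzyloxy)-3-methoxyphenyl]-8-[(1R)-1-(4-(benzyloxy)-3,5-dimethoxyphenyl)ethyl]-2,3-dihydro-4H-chromen-4-one
Conditions: preparative HPLC (silica, or a polysaccharide chiral stationary phase if needed); (2R) fraction: NaOAc, EtOH, reflux, then separated again
Reagents that add atoms: none
Why: Separation of diastereomers with recycling: the two components of 12 differ in the relative configuration of C2 and Cα and should be separable by chromatography. The unwanted (2R) fraction is epimerised at C2 by retro-oxa-Michael opening to chalcone 11 and oxa-Michael reclosure, which can only return the 8-substituted flavanone because 11 has a single free phenol, so repeated cycles funnel the material into 13. The C2 configuration is to be assigned from the circular dichroism of the flavanone chromophore.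

Step 10
Reactants: 13 (2S)-5,7-bis(benzyloxy)-2-[4-(benzyloxy)-3-methoxyphenyl]-8-[(1R)-1-(4-(benzyloxy)-3,5-dimethoxyphenyl)ethyl]-2,3-dihydro-4H-chromen-4-one
Product: 14 (2S)-5,7-dihydroxy-2-(4-hydroxy-3-methoxyphenyl)-8-[(1R)-1-(4-hydroxy-3,5-dimethoxyphenyl)ethyl]-2,3-dihydro-4H-chromen-4-one
Conditions: H2 (1 atm), Pd/C, EtOAc/MeOH, rt
Reagents that add atoms: none
Why: Hydrogenolysis of four aryl benzyl ethers under neutral conditions, which should leave the chelated C4 ketone and both stereocentres untouched and give no chance for ring opening to a chalcone; the reaction is stopped after four equivalents of H2 to spare the benzylic C2–O1 bond.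

Step 11
Reactants: 14 (2S)-5,7-dihydroxy-2-(4-hydroxy-3-methoxyphenyl)-8-[(1R)-1-(4-hydroxy-3,5-dimethoxyphenyl)ethyl]-2,3-dihydro-4H-chromen-4-one
Product: 16 3,5,7-trihydroxy-2-(4-hydroxy-3-methoxyphenyl)-8-[(1R)-1-(4-hydroxy-3,5-dimethoxyphenyl)ethyl]-4H-chromen-4-one (the target), via (2R,3R)-dihydroflavonol 15 (not isolated)
Conditions: recombinant bifunctional flavonol synthase (chosen from a panel to give 16 via the (2R,3R)-dihydroflavonol), FeSO4, 2-oxoglutarate, sodium ascorbate, catalase, air, HEPES buffer pH 7 with 5% DMSO, 30 °C
Reagents that add atoms: dioxygen, O=O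
Why: Proposed new method: flavonol synthases convert (2S)-naringenin and related 5,7-dihydroxyflavanones into flavonols, but a flavanone with a bulky benzylic group on C8 has not been shown to be a substrate, so the step extends that reaction type and depends on screening or engineering an enzyme that tolerates 8-substitution. At the divalent iron centre, O2 and 2-oxoglutarate give succinate, CO2 and a tetravalent iron-oxo species, which abstracts a hydrogen from C3 of 14; hydroxyl rebound gives the trans (2R,3R)-dihydroflavonol 15. A second turnover removes the hydrogens on C2 and C3 of 15 and leaves the C2–C3 double bond of 16. No ring closes, and the only new stereocentre, C3 of 15, is set by the enzyme anti to ring B and erased in the desaturation, while Cα is not touched. The selectivity required is C3–H over the weaker, doubly benzylic Cα–H. It is secured by the 5-hydroxy-4-keto chelate, the 7-hydroxyl and the 4'-hydroxyl of 14, which anchor the chromanone so that C3 faces the iron while Cα is held away from it, and by the absence of any freely diffusing oxidant (catalase removes H2O2). The same binding mode selects the 2S configuration, and ascorbate keeps the iron divalent.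

## Compound list

1 | 1-(4-hydroxy-3,5-dimethoxyphenyl)ethanone (acetosyringone) | CC(=O)c1cc(OC)c(O)c(OC)c1 | starting material
2 | 1-[4-(benzyloxy)-3,5-dimethoxyphenyl]ethanone | CC(=O)c1cc(OC)c(OCc2ccccc2)c(OC)c1 | intermediate
3 | N'-{(1E)-1-[4-(benzyloxy)-3,5-dimethoxyphenyl]ethylidene}-4-methylbenzenesulfonohydrazide | COc1cc(/C(C)=N/NS(=O)(=O)c2ccc(C)cc2)cc(OC)c1OCc1ccccc1 | intermediate
4 | 1-(2,4,6-trihydroxyphenyl)ethanone | CC(=O)c1c(O)cc(O)cc1O | starting material
5 | 1-[2,4-bis(benzyloxy)-6-hydroxyphenyl]ethanone | CC(=O)c1c(O)cc(OCc2ccccc2)cc1OCc1ccccc1 | intermediate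
6 | 1-[4,6-bis(benzyloxy)-2-hydroxy-3-iodophenyl]ethanone | CC(=O)c1c(O)c(I)c(OCc2ccccc2)cc1OCc1ccccc1 | intermediate
7 | 2-(benzyloxy)-5-(1-diazoethyl)-1,3-dimethoxybenzene | COc1cc(C(C)=[N+]=[N-])cc(OC)c1OCc1ccccc1 | intermediate
8 | 1-{4,6-bis(benzyloxy)-3-[1-(4-(benzyloxy)-3,5-dimethoxyphenyl)ethenyl]-2-hydroxyphenyl}ethanone | CC(=O)c1c(O)c(C(=C)c2cc(OC)c(OCc3ccccc3)c(OC)c2)c(OCc2ccccc2)cc1OCc1ccccc1 | intermediate
9 | 1-{4,6-bis(benzyloxy)-3-[(1R)-1-(4-(benzyloxy)-3,5-dimethoxyphenyl)ethyl]-2-hydroxyphenyl}ethanone | CC(=O)c1c(O)c([C@H](C)c2cc(OC)c(OCc3ccccc3)c(OC)c2)c(OCc2ccccc2)cc1OCc1ccccc1 | intermediate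
10 | 4-(benzyloxy)-3-methoxybenzaldehyde | COc1cc(C=O)ccc1OCc1ccccc1 | starting material
11 | (2E)-1-{4,6-bis(benzyloxy)-3-[(1R)-1-(4-(benzyloxy)-3,5-dimethoxyphenyl)ethyl]-2-hydroxyphenyl}-3-[4-(benzyloxy)-3-methoxyphenyl]prop-2-en-1-one | COc1cc(/C=C/C(=O)c2c(O)c([C@H](C)c3cc(OC)c(OCc4ccccc4)c(OC)c3)c(OCc3ccccc3)cc2OCc2ccccc2)ccc1OCc1ccccc1 | intermediate
12 | (2RS)-5,7-bis(benzyloxy)-2-[4-(benzyloxy)-3-methoxyphenyl]-8-[(1R)-1-(4-(benzyloxy)-3,5-dimethoxyphenyl)ethyl]-2,3-dihydro-4H-chromen-4-one (pair of C2 epimers, C2 not defined) | COc1cc(C2CC(=O)c3c(OCc4ccccc4)cc(OCc4ccccc4)c([C@H](C)c4cc(OC)c(OCc5ccccc5)c(OC)c4)c3O2)ccc1OCc1ccccc1 | intermediate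
13 | (2S)-5,7-bis(benzyloxy)-2-[4-(benzyloxy)-3-methoxyphenyl]-8-[(1R)-1-(4-(benzyloxy)-3,5-dimethoxyphenyl)ethyl]-2,3-dihydro-4H-chromen-4-one | COc1cc([C@@H]2CC(=O)c3c(OCc4ccccc4)cc(OCc4ccccc4)c([C@H](C)c4cc(OC)c(OCc5ccccc5)c(OC)c4)c3O2)ccc1OCc1ccccc1 | intermediate
14 | (2S)-5,7-dihydroxy-2-(4-hydroxy-3-methoxyphenyl)-8-[(1R)-1-(4-hydroxy-3,5-dimethoxyphenyl)ethyl]-2,3-dihydro-4H-chromen-4-one | COc1cc([C@@H]2CC(=O)c3c(O)cc(O)c([C@H](C)c4cc(OC)c(O)c(OC)c4)c3O2)ccc1O | intermediate
15 | (2R,3R)-3,5,7-trihydroxy-2-(4-hydroxy-3-methoxyphenyl)-8-[(1R)-1-(4-hydroxy-3,5-dimethoxyphenyl)ethyl]-2,3-dihydro-4H-chromen-4-one | COc1cc([C@H]2Oc3c([C@H](C)c4cc(OC)c(O)c(OC)c4)c(O)cc(O)c3C(=O)[C@@H]2O)ccc1O | intermediate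
16 | 3,5,7-trihydroxy-2-(4-hydroxy-3-methoxyphenyl)-8-[(1R)-1-(4-hydroxy-3,5-dimethoxyphenyl)ethyl]-4H-chromen-4-one | COc1cc(-c2oc3c([C@H](C)c4cc(OC)c(O)c(OC)c4)c(O)cc(O)c3c(=O)c2O)ccc1O | target

## Step count and least certain steps

Total: 11 steps. Longest linear sequence: 9 steps (steps 3 to 11 from 4; equally steps 1, 2 and 5 to 11 from 1).

**Step 11 (key step, bears the label "Proposed new method:").**
- What may go wrong: the C8 substituent may prevent productive binding, so that turnover stalls or 2-oxoglutarate is decarboxylated without substrate oxidation. The second oxidation may lag, leaving material at the stage of 15. During long incubations, slow non-enzymatic opening of ring C in 14 could erode C2 and leak into the 6-substituted series.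
- Fallback (known chemistry, from 11 back to 16): chalcone 11 is cyclised oxidatively with catalytic I2 in DMSO at 120 °C to the tetra-O-benzyl flavone F1. Dimethyldioxirane in acetone/CH2Cl2 at 0 °C epoxidises the C2–C3 double bond to the flavone 2,3-oxide F2. A trace of p-TsOH opens F2 to the tetra-O-benzyl flavonol F3. Hydrogenolysis over Pd/C then gives 16. The oxidants meet Cα–H only while the syringyl oxygen is benzylated, so the quinone methide pathway is closed, and C2 configuration no longer matters, so steps 8 to 10 are bypassed.

**Step 5.**
- What may go wrong: oxidative addition and carbene insertion at the doubly ortho-substituted iodide may be slow, so that protodeiodination of 6, arylation of the acetyl enolate and self-decomposition of diazoalkane 7 (azine formation, 1,2-hydrogen shift to the styrene) take over.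
- Fallback (from 2 and 6 back to 8): the bond is made by a Suzuki–Miyaura coupling instead of carbene insertion. Ketone 2 is converted with KN(SiMe3)2 and PhNTf2 at −78 °C into the enol triflate F4. Borylation with B2pin2, PdCl2(PPh3)2 and KOPh gives the alkenylboronate F5. F5 is coupled with 6 using Pd(OAc)2, SPhos and K3PO4 in toluene/water to give 8.

**Step 6.**
- What may go wrong: facial selectivity may be poor, or the chelating ortho-hydroxy ketone may inhibit the cationic iridium catalyst. Acid generated from the iridium hydride could also protonate the electron-rich alkene.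
- Fallback (from 8 back to 9): stereocontrol is replaced by resolution. Hydrogenation of 8 with RhCl(PPh3)3 and H2 in toluene/EtOH gives the racemic ketone F6, and preparative chromatography on a chiral stationary phase separates 9 from its enantiomer F7.

**Step 9.**
- What may go wrong: the two C2 epimers in 12 may separate incompletely on a preparative scale, and material may be lost over repeated epimerisation cycles, in which part of it rests as chalcone 11 at equilibrium.
- Fallback (from 12 back to 16): the selection is left to the enzyme. The unseparated 12 is hydrogenolysed as in step 10 to 14 together with its (2R) epimer F8, and step 11 is run on this mixture. With a panel hit selective for the (2S) epimer, only 14 should be oxidised, and unreacted F8 is removed from 16 by chromatography. If step 11 itself has to be replaced, its fallback starts from 11 and needs no separation at C2.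

## Further compounds

F1 | step 11 | 5,7-bis(benzyloxy)-2-[4-(benzyloxy)-3-methoxyphenyl]-8-[(1R)-1-(4-(benzyloxy)-3,5-dimethoxyphenyl)ethyl]-4H-chromen-4-one | COc1cc(-c2cc(=O)c3c(OCc4ccccc4)cc(OCc4ccccc4)c([C@H](C)c4cc(OC)c(OCc5ccccc5)c(OC)c4)c3o2)ccc1OCc1ccccc1
F2 | step 11 | 5,7-bis(benzyloxy)-2-[4-(benzyloxy)-3-methoxyphenyl]-8-[(1R)-1-(4-(benzyloxy)-3,5-dimethoxyphenyl)ethyl]-2,3-epoxy-2,3-dihydro-4H-chromen-4-one (epoxide configuration not defined) | COc1cc(C23OC2C(=O)c2c(OCc4ccccc4)cc(OCc4ccccc4)c([C@H](C)c4cc(OC)c(OCc5ccccc5)c(OC)c4)c2O3)ccc1OCc1ccccc1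
F3 | step 11 | 5,7-bis(benzyloxy)-2-[4-(benzyloxy)-3-methoxyphenyl]-8-[(1R)-1-(4-(benzyloxy)-3,5-dimethoxyphenyl)ethyl]-3-hydroxy-4H-chromen-4-one | COc1cc(-c2oc3c([C@H](C)c4cc(OC)c(OCc5ccccc5)c(OC)c4)c(OCc4ccccc4)cc(OCc4ccccc4)c3c(=O)c2O)ccc1OCc1ccccc1
F4 | step 5 | 1-[4-(benzyloxy)-3,5-dimethoxyphenyl]ethenyl trifluoromethanesulfonate | COc1cc(C(=C)OS(=O)(=O)C(F)(F)F)cc(OC)c1OCc1ccccc1
F5 | step 5 | 2-{1-[4-(benzyloxy)-3,5-dimethoxyphenyl]ethenyl}-4,4,5,5-tetramethyl-1,3,2-dioxaborolane | COc1cc(C(=C)B2OC(C)(C)C(C)(C)O2)cc(OC)c1OCc1ccccc1
F6 | step 6 | racemic 1-{4,6-bis(benzyloxy)-3-[1-(4-(benzyloxy)-3,5-dimethoxyphenyl)ethyl]-2-hydroxyphenyl}ethanone | CC(=O)c1c(O)c(C(C)c2cc(OC)c(OCc3ccccc3)c(OC)c2)c(OCc2ccccc2)cc1OCc1ccccc1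
F7 | step 6 | 1-{4,6-bis(benzyloxy)-3-[(1S)-1-(4-(benzyloxy)-3,5-dimethoxyphenyl)ethyl]-2-hydroxyphenyl}ethanone | CC(=O)c1c(O)c([C@@H](C)c2cc(OC)c(OCc3ccccc3)c(OC)c2)c(OCc2ccccc2)cc1OCc1ccccc1
F8 | step 9 | (2R)-5,7-dihydroxy-2-(4-hydroxy-3-methoxyphenyl)-8-[(1R)-1-(4-hydroxy-3,5-dimethoxyphenyl)ethyl]-2,3-dihydro-4H-chromen-4-one | COc1cc([C@H]2CC(=O)c3c(O)cc(O)c([C@H](C)c4cc(OC)c(O)c(OC)c4)c3O2)ccc1O
A1 | alternative 1 | 3,5,7-tris(benzyloxy)-2-[4-(benzyloxy)-3-methoxyphenyl]-8-[(1R)-1-(4-(benzyloxy)-3,5-dimethoxyphenyl)ethyl]-4H-chromen-4-one | COc1cc(-c2oc3c([C@H](C)c4cc(OC)c(OCc5ccccc5)c(OC)c4)c(OCc4ccccc4)cc(OCc4ccccc4)c3c(=O)c2OCc2ccccc2)ccc1OCc1ccccc1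
A2 | alternative 1 | 2-(benzyloxy)-1-{4,6-bis(benzyloxy)-3-[(1R)-1-(4-(benzyloxy)-3,5-dimethoxyphenyl)ethyl]-2-bromophenyl}-3-[4-(benzyloxy)-3-methoxyphenyl]propane-1,3-dione | COc1cc(C(=O)C(OCc2ccccc2)C(=O)c2c(Br)c([C@H](C)c3cc(OC)c(OCc4ccccc4)c(OC)c3)c(OCc3ccccc3)cc2OCc2ccccc2)ccc1OCc1ccccc1
A3 | alternative 2 | 3,5-bis(benzyloxy)-2-[(1R)-1-(4-(benzyloxy)-3,5-dimethoxyphenyl)ethyl]phenol | Oc1cc(OCc2ccccc2)cc(OCc2ccccc2)c1[C@H](C)c1cc(OC)c(OCc2ccccc2)c(OC)c1
A4 | alternative 2 | 3,5-bis(benzyloxy)-2-[1-(4-(benzyloxy)-3,5-dimethoxyphenyl)ethenyl]phenol | Oc1cc(OCc2ccccc2)cc(OCc2ccccc2)c1C(=C)c1cc(OC)c(OCc2ccccc2)c(OC)c1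
A5 | alternative 2 | 2-(benzyloxy)-5-bromo-1,3-dimethoxybenzene | COc1cc(Br)cc(OC)c1OCc1ccccc1
A6 | alternative 3 | 5,7-bis(benzyloxy)-2-[4-(benzyloxy)-3-methoxyphenyl]-8-[(1R)-1-(4-(benzyloxy)-3,5-dimethoxyphenyl)ethyl]-4H-chromen-4-one | COc1cc(-c2cc(=O)c3c(OCc4ccccc4)cc(OCc4ccccc4)c([C@H](C)c4cc(OC)c(OCc5ccccc5)c(OC)c4)c3o2)ccc1OCc1ccccc1
A7 | alternative 3 | 5,7-bis(benzyloxy)-8-[(1R)-1-(4-(benzyloxy)-3,5-dimethoxyphenyl)ethyl]-4H-chromen-4-one | O=c1ccoc2c([C@H](C)c3cc(OC)c(OCc4ccccc4)c(OC)c3)c(OCc3ccccc3)cc(OCc3ccccc3)c12
A8 | alternative 3 | [4-(benzyloxy)-3-methoxyphenyl]boronic acid | COc1cc(B(O)O)ccc1OCc1ccccc1
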